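**Assumption:** the target SMILES has no stereocentre and no stereogenic double bond, so the molecule is achiral and there is no enantiomer to control. The only stereo-elements in the route are transient (racemic carbinol 8, E-chalcone 18) and are erased.

## Retrosynthetic overview
1. Target ⇐ removal of four MOM ethers from a protected flavonol; the pyranone ring (ring C) is the only ring built, last, by Algar–Flynn–Oyamada oxidative cyclisation of a 2'-hydroxychalcone.
2. Chalcone ⇐ late Claisen–Schmidt union of an A-ring acetophenone (23 heavy atoms) and a B-ring benzaldehyde (26 heavy atoms).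
3. A-ring acetophenone ⇐ resorcinol: Ir C–H borylation/oxidation gives the phloroglucinol pattern, a Claisen rearrangement of a symmetric aryl prenyl ether sets the 1,1-dimethylallyl group, and ortho-formylation/MeMgBr/oxidation adds the acetyl.
4. B-ring aldehyde ⇐ catechol: dibromination, mono Br/Mg exchange–formylation, then two prenylations with prenyl bromide (lithiation between Br and OMOM, then Br/Li exchange).
5. Rings A and B are carried aromatic from resorcinol and catechol; ring C closes at step 16.

## Fragment A (steps 1–7)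

**Step 1**
Reactants: 1 resorcinol
Product: 2 1,3-bis(methoxymethoxy)benzene
Conditions: NaH, MOMCl, DMF, 0 °C → rt
Reagents that add atoms: chloromethyl methyl ether, COCCl
Why: Williamson-type O-alkylation of both phenoxides; MOM is stable to all base, organometallic and thermal steps ahead.

**Step 2**
Reactants: 2
Product: 3 3,5-bis(methoxymethoxy)phenol
Conditions: [Ir(OMe)(cod)]2 (cat.), dtbpy, B2pin2, THF, 80 °C; then 30% H2O2, aq NaOH, 0 °C → rt
Reagents that add atoms: hydrogen peroxide, OO
Why: Ir-catalysed C–H borylation is sterically controlled, so only C5 (the one C–H with no ortho substituent) reacts, and alkaline peroxide oxidises the aryl–Bpin to the phenol.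

**Step 3**
Reactants: 3; 4 prenyl bromide (1-bromo-3-methylbut-2-ene)
Product: 5 1,3-bis(methoxymethoxy)-5-[(3-methylbut-2-en-1-yl)oxy]benzene
Conditions: K2CO3, acetone, reflux
Reagents that add atoms: none (prenyl unit from 4)
Why: Williamson O-alkylation of the phenoxide (SN2 on the primary allylic bromide).

**Step 4**
Reactants: 5
Product: 6 3,5-bis(methoxymethoxy)-2-(2-methylbut-3-en-2-yl)phenol
Conditions: PhNEt2, 170 °C, sealed tube, Ar, ~3 h (stop at full conversion)
Reagents that add atoms: none
Why: aromatic Claisen [3,3] rearrangement delivers the prenyl γ-carbon to an ortho carbon, giving the 1,1-dimethylallyl group; the two ortho positions are symmetry-equivalent, so there is one ortho product, and the phenol released is the one needed beside the tert-allyl group.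

**Step 5**
Reactants: 6
Product: 7 2-hydroxy-4,6-bis(methoxymethoxy)-3-(2-methylbut-3-en-2-yl)benzaldehyde
Conditions: MgCl2, Et3N, (CH2O)n, MeCN, reflux
Reagents that add atoms: paraformaldehyde, C=O
Why: Casiraghi–Skattebøl formylation goes through the magnesium phenoxide and is strictly ortho to OH; the only free ortho position is C6.

**Step 6**
Reactants: 7
Product: 8 1-[2-hydroxy-4,6-bis(methoxymethoxy)-3-(2-methylbut-3-en-2-yl)phenyl]ethan-1-ol (racemic)
Conditions: MeMgBr (3.5 equiv), THF, 0 °C → rt; sat. NH4Cl
Reagents that add atoms: methylmagnesium bromide, C[Mg]Br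
Why: Grignard addition to the aldehyde after phenoxide formation; the new carbinol centre is racemic and is destroyed in the next step.

**Step 7**
Reactants: 8
Product: 9 1-[2-hydroxy-4,6-bis(methoxymethoxy)-3-(2-methylbut-3-en-2-yl)phenyl]ethan-1-one
Conditions: activated MnO2, CH2Cl2, rt (crude 8 used directly)
Reagents that add atoms: none
Why: chemoselective benzylic alcohol oxidation; MnO2 leaves the isolated alkene and MOM ethers untouched and the product is stabilised by the OH···O=C hydrogen bond.

## Fragment B (steps 8–14)

**Step 8**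
Reactants: 10 catechol
Product: 11 4,5-dibromobenzene-1,2-diol
Conditions: Br2 (2.05 equiv), AcOH, 10 °C → rt
Reagents that add atoms: bromine, BrBr
Why: electrophilic aromatic bromination para to each hydroxyl gives the symmetric 4,5-dibromide.

**Step 9**
Reactants: 11
Product: 12 1,2-dibromo-4,5-bis(methoxymethoxy)benzene
Conditions: MOMCl, iPr2NEt, CH2Cl2, 0 °C → rt
Reagents that add atoms: chloromethyl methyl ether, COCCl
Why: O-alkylation of both phenols; MOM later acidifies the adjacent ring C–H for step 12.

**Step 10**
Reactants: 12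
Product: 13 2-bromo-4,5-bis(methoxymethoxy)benzaldehyde
Conditions: iPrMgCl·LiCl (1.05 equiv), THF, −15 °C; then DMF, → rt; aq NH4Cl
Reagents that add atoms: N,N-dimethylformamide, CN(C)C=O
Why: mono Br/Mg exchange on the symmetric dibromide gives a single 2-bromoarylmagnesium species (stable below 0 °C, no aryne), which DMF formylates (Bouveault).

**Step 11**
Reactants: 13
Product: 14 1-bromo-2-(dimethoxymethyl)-4,5-bis(methoxymethoxy)benzene
Conditions: HC(OMe)3, MeOH, PPTS (cat.), rt; Et3N quench
Reagents that add atoms: trimethyl orthoformate, COC(OC)OC (with methanol, CO)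
Why: mild acetalisation masks the aldehyde against LDA and t-BuLi; aryl MOM ethers survive catalytic PPTS under anhydrous conditions.

**Step 12**
Reactants: 14; 4 prenyl bromide
Product: 15 2-bromo-1-(dimethoxymethyl)-4,5-bis(methoxymethoxy)-3-(3-methylbut-2-en-1-yl)benzene
Conditions: LDA (1.15 equiv), THF, −78 °C, 1 h; CuBr·SMe2, −78 °C; then 4, −78 → 0 °C
Reagents that add atoms: none (prenyl unit from 4)
Why: LDA removes the most acidic ring proton, the one flanked by Br and OMOM, without Br/Li exchange; transmetalation to copper at −78 °C suppresses aryne formation and gives α (SN2) allylation.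

**Step 13**
Reactants: 15; 4 prenyl bromide
Product: 16 1-(dimethoxymethyl)-4,5-bis(methoxymethoxy)-2,3-bis(3-methylbut-2-en-1-yl)benzene
Conditions: t-BuLi (2.1 equiv), THF, −78 °C; CuBr·SMe2; then 4, −78 °C → rt
Reagents that add atoms: none (prenyl unit from 4)
Why: Br/Li exchange at −78 °C is faster than any deprotonation, and the arylcopper is then allylated at the primary carbon of prenyl bromide.

**Step 14**
Reactants: 16
Product: 17 4,5-bis(methoxymethoxy)-2,3-bis(3-methylbut-2-en-1-yl)benzaldehyde
Conditions: PPTS (cat.), acetone/H2O 10:1, rt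
Reagents that add atoms: water, O
Why: the benzaldehyde dimethyl acetal hydrolyses under much milder acid than aryl MOM ethers or prenyl groups tolerate.

## Coupling and endgame (steps 15–17)

**Step 15**
Reactants: 9; 17
Product: 18 (E)-1-[2-hydroxy-4,6-bis(methoxymethoxy)-3-(2-methylbut-3-en-2-yl)phenyl]-3-[4,5-bis(methoxymethoxy)-2,3-bis(3-methylbut-2-en-1-yl)phenyl]prop-2-en-1-one
Conditions: KOH (excess), EtOH/H2O, rt, Ar, 36–48 h
Reagents that add atoms: none
Why: Claisen–Schmidt aldol condensation of the methyl ketone enolate with the non-enolisable aldehyde; E1cB dehydration gives the thermodynamic E-enone.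

**Step 16**
Reactants: 18
Product: 19 3-hydroxy-5,7-bis(methoxymethoxy)-8-(2-methylbut-3-en-2-yl)-2-[4,5-bis(methoxymethoxy)-2,3-bis(3-methylbut-2-en-1-yl)phenyl]-4H-chromen-4-one
Conditions: 30% H2O2 (6 equiv), 2 M aq NaOH, MeOH/THF, 0 °C → rt
Reagents that add atoms: hydrogen peroxide, OO
Why: Algar–Flynn–Oyamada reaction: the 2'-phenoxide closes onto the enone β-carbon, the enolate is hydroxylated by peroxide, and the dihydroflavonol oxidises to the flavonol. HOO⁻ is nucleophilic and does not epoxidise the isolated prenyl and vinyl alkenes; only the 2'-OH is free, so the tert-allyl group ends at C8.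

**Step 17**
Reactants: 19
Product: 20 Broussoflavonol C
Conditions: 3 M aq HCl/MeOH (1:5), 45 °C, Ar, 2–3 h (monitor, stop at completion)
Reagents that add atoms: none
Why: acid-catalysed acetal cleavage of the four aryl MOM ethers; dilute acid in methanol at moderate temperature is mild enough to leave the ortho-prenyl phenol uncyclised.

## Compound list
1 | resorcinol | Oc1cccc(O)c1 | starting material
2 | 1,3-bis(methoxymethoxy)benzene | COCOc1cccc(OCOC)c1 | intermediate
3 | 3,5-bis(methoxymethoxy)phenol | COCOc1cc(O)cc(OCOC)c1 | intermediate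
4 | prenyl bromide | CC(C)=CCBr | starting material
5 | 1,3-bis(methoxymethoxy)-5-(prenyloxy)benzene | COCOc1cc(OCC=C(C)C)cc(OCOC)c1 | intermediate
6 | 3,5-bis(methoxymethoxy)-2-(2-methylbut-3-en-2-yl)phenol | C=CC(C)(C)c1c(O)cc(OCOC)cc1OCOC | intermediate
7 | 2-hydroxy-4,6-bis(methoxymethoxy)-3-(2-methylbut-3-en-2-yl)benzaldehyde | C=CC(C)(C)c1c(O)c(C=O)c(OCOC)cc1OCOC | intermediate
8 | 1-[2-hydroxy-4,6-bis(methoxymethoxy)-3-(2-methylbut-3-en-2-yl)phenyl]ethanol (racemic) | C=CC(C)(C)c1c(O)c(C(C)O)c(OCOC)cc1OCOC | intermediate
9 | 1-[2-hydroxy-4,6-bis(methoxymethoxy)-3-(2-methylbut-3-en-2-yl)phenyl]ethanone | C=CC(C)(C)c1c(O)c(C(C)=O)c(OCOC)cc1OCOC | intermediate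
10 | catechol | Oc1ccccc1O | starting material
11 | 4,5-dibromobenzene-1,2-diol | Oc1cc(Br)c(Br)cc1O | intermediate
12 | 1,2-dibromo-4,5-bis(methoxymethoxy)benzene | COCOc1cc(Br)c(Br)cc1OCOC | intermediate
13 | 2-bromo-4,5-bis(methoxymethoxy)benzaldehyde | COCOc1cc(Br)c(C=O)cc1OCOC | intermediate
14 | 1-bromo-2-(dimethoxymethyl)-4,5-bis(methoxymethoxy)benzene | COCOc1cc(Br)c(C(OC)OC)cc1OCOC | intermediate
15 | 2-bromo-1-(dimethoxymethyl)-4,5-bis(methoxymethoxy)-3-prenylbenzene | COCOc1cc(C(OC)OC)c(Br)c(CC=C(C)C)c1OCOC | intermediate
16 | 1-(dimethoxymethyl)-4,5-bis(methoxymethoxy)-2,3-diprenylbenzene | COCOc1cc(C(OC)OC)c(CC=C(C)C)c(CC=C(C)C)c1OCOC | intermediate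
17 | 4,5-bis(methoxymethoxy)-2,3-diprenylbenzaldehyde | COCOc1cc(C=O)c(CC=C(C)C)c(CC=C(C)C)c1OCOC | intermediate
18 | (E)-2'-hydroxychalcone (tetra-MOM) | C=CC(C)(C)c1c(O)c(C(=O)/C=C/c2cc(OCOC)c(OCOC)c(CC=C(C)C)c2CC=C(C)C)c(OCOC)cc1OCOC | intermediate
19 | 5,7,3',4'-tetra-O-MOM Broussoflavonol C | C=CC(C)(C)c1c(OCOC)cc(OCOC)c2c(=O)c(O)c(-c3cc(OCOC)c(OCOC)c(CC=C(C)C)c3CC=C(C)C)oc12 | intermediate
20 | Broussoflavonol C | C=CC(C)(C)c1c(O)cc(O)c2c(=O)c(O)c(-c3cc(O)c(O)c(CC=C(C)C)c3CC=C(C)C)oc12 | target

## Totals
- Total step count: 17.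
- Longest linear sequence: 10 steps (steps 1–7 then 15–17; the other branch, steps 8–14 then 15–17, is also 10).

## Three steps most likely to fail, with fallbacks
1. **Step 16 (AFO cyclisation).** A 6'-alkoxy group and an ortho-substituted B ring both favour α-attack to the aurone, or a stalled flavanone. Fallback: drop the chalcone and use a Baker–Venkataraman sequence. Oxidise 17 to the benzoic acid, esterify it onto the 2-OH of 9, rearrange with base to the 1,3-diketone, cyclodehydrate to the flavone, then introduce the 3-OH by C3 lithiation (LDA), B(OMe)3 and H2O2.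
2. **Step 4 (Claisen rearrangement).** Competing para-Claisen–Cope migration to the 4-prenyl phenol, abnormal Claisen, or cyclisation to a dihydrobenzofuran. Fallback: move the [3,3] shift to a late, chelation-controlled stage. Carry the A ring as 2-hydroxy-4-prenyloxy-6-(MOM-oxy)acetophenone through the chalcone and flavonol, then rearrange the 5-hydroxy-7-prenyloxyflavonol, where H-bond bond fixation directs the 1,1-dimethylallyl group to C8.
3. **Step 12 (lithiation between Br and OMOM, then prenylation).** Risks are aryne formation, halogen dance, or SN2' allylation. Fallback: install both prenyls by Pd catalysis instead of aryl-metal alkylation. Make 2,3-dibromo-4,5-bis(MOM-oxy)benzaldehyde by stepwise 5,6-dibromination of 3,4-dihydroxybenzaldehyde and MOM protection, then run a double Suzuki (prenyl-Bpin, linear-selective ligand) or Stille (prenyl-SnBu3) coupling.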